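**Analysis of the target**

The target 16 is a 3,4-dihydrocoumarin (chroman-2-one). Benzene ring A (C4a, C5, C6, C7, C8, C8a) is fused to a six-membered lactone ring (O1, C2, C3, C4, C4a, C8a). Ring A carries a free hydroxyl at C7 and an (E)-4-hydroxy-3-methoxystyryl group at C5, and C4 carries a 4-hydroxy-3-methoxyphenyl (guaiacyl) group. C4 is the only stereocenter. It is R-configured, a doubly benzylic methine β to the lactone carbonyl, and has no stereochemical relation to the only other stereo element, the E alkene. The aryl ester lactone opens easily with base, alcohols or amines. The three phenols and the para-oxygenated stilbene are sensitive to oxidants and strong acid, and the stilbene rules out any late hydrogenation. The difficulty is C4: its two aryl groups are electronically alike, it sits in the crowded bay next to the C5 styryl group, and no neighbouring stereocenter can relay its configuration, so a catalyst has to set it. The route rests on the fact that C2 is a single carbonyl carbon between O1 and C3. Taking it out as carbon monoxide leaves O1 as a phenol on C8a and C3/C4 as the terminal and internal carbons of a 1,1-diarylethene on C4a, so ring closure and creation of the C4–H stereocenter can be one event.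

**Retrosynthetic reasoning**

16 from 15. The last operation frees the three phenols by cutting three O–CH2Ph bonds. One protecting group on all three phenols survives the organomagnesium, ylide, acid/CO and palladium steps and comes off in one operation. Because of the stilbene, the removal must be non-reductive: a Lewis acid with a cation scavenger at low temperature, which has to spare the two aryl methyl ethers, the lactone and the alkene.

15 from 12 and 14. The C5–alkene bond of the stilbene is cut. This alkene has to be introduced after the carbonylation, because it would otherwise compete with the 1,1-diarylethene for the hydride catalyst. C5 therefore carries chlorine through the key step, inert there and a coupling handle afterwards. The forward Heck reaction must arylate the terminal carbon of styrene 14, give the E alkene and leave the lactone closed. Styrene 14 is the benzyl ether of commercial phenol 13.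

12 from 10 and 11. This is the central disconnection: O1–C2 and C2–C3 are cut, C2 leaves as carbon monoxide 11, and the hydrogen on C4 is removed, which gives the 2-(1-arylvinyl)phenol 10. It is made here because one catalytic step then builds the lactone ring and the stereocenter together. The bond formed at the congested carbon C4 is a C–H bond, the least demanding one sterically. The forward reaction needs hydride delivery to C4 from one face, palladium on the terminal carbon, and an untouched C–Cl bond.

10 from 9. The exocyclic C=CH2 is cut back to the ketone of benzophenone 9, whose ortho hydroxyl is already free. The forward step is a one-carbon olefination, and the product has no geometric isomers.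

9 from 8, and 8 from 4 and 7. The ketone comes from carbinol 8 by benzylic oxidation. The bond between the carbinol carbon and the guaiacyl ring is cut, giving salicylaldehyde 4 and aryl Grignard reagent 7 (from bromide 6, from phenol 5). The cut is made on the guaiacyl side because a nucleophilic carbon on ring A between oxygen and chlorine cannot be generated selectively: metalation would go between the two oxygens. An electrophilic carbon at that position is accessible by formylation.

4 from 3, and 3 from 1. In dihydroxy aldehyde 3 the two hydroxyls differ. The one ortho to the formyl group is hydrogen-bonded, so benzylation goes to the para oxygen and leaves free exactly the phenol that later becomes O1. No protection and deprotection of that oxygen is needed. Aldehyde 3 comes from 5-chlororesorcinol 1 by formylation (through iminium salt 2) at the carbon ortho to chlorine and para to a hydroxyl. This one step fixes the whole substitution pattern of ring A.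

**Alternatives that were turned down**

Alternative 1: Ring A is made last. The C4a–C5 bond is cut and the resorcinol is unfolded into the open-chain triketo ester A2, which already carries the C4 stereocenter.
- Forward key step: base forms the enolate of the methylene that becomes C4a, which adds to the cinnamoyl ketone (the future C5). Dehydration and enolisation give resorcinol A1, and acid then removes the acetal and tert-butyl groups and closes the lactone.
- For it: the substitution pattern of ring A is written into the chain, the stilbene is present from the start, and no cross-coupling on a crowded arene is needed. On this point it is stronger than the chosen route, which depends on a Heck reaction next to C4.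
- Against it: A2 has three ketones and several acidic sites. The methylenes flanked by two carbonyls are more acidic than the one that has to react, and their enolates or enol oxygens can add to the enone in a Michael sense or close pyranones. A2 also has to be assembled by repeated acylation of polyanions, with the stereocenter set in a separate asymmetric step, so the route is clearly longer.
- Comparison: the chosen strategy buys ring A as an arene and, in return for the late Heck step, sets C4 and closes the lactone in one catalytic operation.

Alternative 2: The lactone ring is made from the two biogenetic halves. C4–C4a and O1–C2 are cut, giving the stilbene resorcinol A5 and the silylated coniferyl aldehyde A4.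
- Forward key step: a chiral N-heterocyclic carbene and a quinone oxidant turn A4 into an unsaturated acyl azolium. A ring carbon of A5 attacks its β-carbon and the neighbouring phenol takes the acyl group, giving A3; desilylation finishes the synthesis.
- For it: it is the shortest route conceivable, clearly shorter than the chosen one. It needs no protecting group on ring A and no metal, and forms both ring bonds and the stereocenter at once.
- Against it: A5 offers two kinds of nucleophilic carbon, the one between the hydroxyls and the two equivalent ones next to the styryl group. The target needs the latter, the more hindered site, and the bond formed there is the crowded C4–C4a bond. The acyl azolium from A4 carries a para silyloxy donor and is a weak acceptor. The oxidant also meets an electron-rich stilbene phenol. Nothing in A5 helps the catalyst to tell the two faces apart.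
- Comparison: the chosen route is longer, but the position of C4 on ring A is fixed by a formylation of predictable regiochemistry, and the stereocenter is made by adding hydrogen to the crowded carbon.

Alternative 3: The lactone oxygen is inserted last. The C8a–O1 bond is cut, which turns the lactone into the 3-arylindan-1-one A7.
- Forward key step: a peracid adds to the ketone and the ring A carbon migrates to oxygen (Baeyer–Villiger), giving lactone A6. The triflate then serves a Heck reaction and fluoride removes the silyl groups.
- For it: C4 is not touched by the oxidation, and the stereocenter can be set by robust asymmetric chemistry on a rigid five-membered ring. The triflate is a better Heck partner than a chloride, and silyl ethers come off more mildly than benzyl ethers. On these last two points it is stronger than the chosen route.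
- Against it: in A7 the silyloxy group and the triflate are both meta to the migrating aryl carbon, so no donor supports aryl migration and the triflate withdraws. Migration of the methylene, which puts oxygen on the wrong side of the carbonyl, or no reaction at all, is to be feared. The peracid also meets an electron-rich guaiacyl ring, and A7 itself needs a long preparation.
- Comparison: the chosen strategy forms O1–C2 from a phenol that is already in place, so the direction of lactone formation cannot go wrong, and it needs fewer steps.

Key step: step 7

Remark on the chemistry: the sense of induction of the bisphosphine cannot be read from the structure. (R)-DTBM-SEGPHOS is written in step 7 and is replaced by its commercial antipode if a first run shows the 4S lactone.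

**Route**

Step 1
Reactants: 1 5-chlororesorcinol
Product: 3 2-chloro-4,6-dihydroxybenzaldehyde, via iminium chloride 2 (not isolated)
Conditions: POCl3 (1.3 eq), DMF (1.5 eq), MeCN, −15 °C to rt; then H2O, 50 °C
Reagents that add atoms: N,N-dimethylformamide, CN(C)C=O; water, O
Why: Vilsmeier–Haack formylation; the chloroiminium ion should attack the carbon para to one hydroxyl and ortho to the other (and ortho to chlorine) rather than the carbon flanked by both hydroxyls, as is usual for 5-substituted resorcinols. Warm water hydrolyses iminium salt 2 to the aldehyde.

Step 2
Reactants: 3 2-chloro-4,6-dihydroxybenzaldehyde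
Product: 4 4-(benzyloxy)-2-chloro-6-hydroxybenzaldehyde
Conditions: BnBr (1.05 eq), NaHCO3 (1.5 eq), KI (0.1 eq), MeCN, 80 °C
Reagents that add atoms: benzyl bromide, BrCc1ccccc1
Why: Williamson etherification under weak base; the hydroxyl para to the formyl group is the more acidic and is free, whereas the ortho hydroxyl is held in a hydrogen bond to the carbonyl, so mono-benzylation should go to the para oxygen.

Step 3
Reactants: 5 4-bromo-2-methoxyphenol
Product: 6 1-(benzyloxy)-4-bromo-2-methoxybenzene
Conditions: BnBr (1.1 eq), K2CO3 (1.5 eq), DMF, rt
Reagents that add atoms: benzyl bromide, BrCc1ccccc1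
Why: Williamson ether synthesis on a simple phenol; the benzyl ether makes the bromide fit for magnesium insertion.

Step 4
Reactants: 4 4-(benzyloxy)-2-chloro-6-hydroxybenzaldehyde; 6 1-(benzyloxy)-4-bromo-2-methoxybenzene
Product: 8 [4-(benzyloxy)-2-chloro-6-hydroxyphenyl][4-(benzyloxy)-3-methoxyphenyl]methanol (racemic), via arylmagnesium bromide 7 (not isolated)
Conditions: 6 (2.5 eq), Mg turnings, I2 (cat.), THF, 50 °C; then 4, THF, 0 °C to rt; H2O, sat. aq. NH4Cl; crude product taken on
Reagents that add atoms: none
Why: Grignard formation and 1,2-addition; the first equivalent of 7 deprotonates the phenol and the second adds to the resulting magnesium chelate of the salicylaldehyde. The carbinol center forms racemic, which does not matter because step 5 removes it; the acid-labile carbinol is not purified on silica.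

Step 5
Reactants: 8 [4-(benzyloxy)-2-chloro-6-hydroxyphenyl][4-(benzyloxy)-3-methoxyphenyl]methanol
Product: 9 [4-(benzyloxy)-2-chloro-6-hydroxyphenyl][4-(benzyloxy)-3-methoxyphenyl]methanone
Conditions: activated MnO2 (15 eq), CH2Cl2, rt
Reagents that add atoms: none
Why: Heterogeneous MnO2 oxidation of a doubly benzylic alcohol; the phenol is tolerated and the product ketone is stabilised by the hydrogen bond to the ortho hydroxyl.

Step 6
Reactants: 9 [4-(benzyloxy)-2-chloro-6-hydroxyphenyl][4-(benzyloxy)-3-methoxyphenyl]methanone
Product: 10 5-(benzyloxy)-2-{1-[4-(benzyloxy)-3-methoxyphenyl]vinyl}-3-chlorophenol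
Conditions: Ph3PCH3Br (3.0 eq), KOt-Bu (3.0 eq), THF, 0 °C to 65 °C
Reagents that add atoms: methyltriphenylphosphonium bromide, C[P+](c1ccccc1)(c1ccccc1)c1ccccc1.[Br-]
Why: Wittig methylenation; excess ylide first deprotonates the phenol, the small unstabilised ylide then adds to the hindered diaryl ketone, and loss of Ph3PO gives the 1,1-diarylethene, which has no geometric isomers.

Step 7
Reactants: 10 5-(benzyloxy)-2-{1-[4-(benzyloxy)-3-methoxyphenyl]vinyl}-3-chlorophenol; 11 carbon monoxide
Product: 12 (R)-7-(benzyloxy)-4-[4-(benzyloxy)-3-methoxyphenyl]-5-chlorochroman-2-one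
Conditions: Pd(OAc)2 (5 mol %), (R)-DTBM-SEGPHOS (6 mol %), TsOH·H2O (20 mol %), CO (20 bar), toluene, 60 °C
Reagents that add atoms: none
Why: Pd(OAc)2, the bisphosphine, TsOH and CO should generate a cationic chiral palladium hydride; the closest known reaction type is the palladium-catalysed asymmetric hydroesterification of 1,1-disubstituted vinylarenes with CO and an O–H nucleophile, here in its intramolecular, lactone-forming version with an ortho phenol. The hydride adds across the alkene of 10 with hydrogen to the diaryl carbon (C4) and palladium to the CH2 terminus (C3); the opposite regiochemistry would put palladium on a fully substituted diarylmethyl carbon, where CO insertion is blocked and the adduct can only revert by β-hydride elimination. CO then inserts into the Pd–C3 bond to give the acyl palladium (new C2–C3 bond), and the ortho hydroxyl attacks the acyl carbon (new O1–C2 bond), a 6-exo-trig acyl substitution that closes the lactone ring and returns the palladium hydride. The C4 stereocenter is under catalyst control: the chiral bisphosphine pocket decides the alkene face that receives hydrogen, and since hydropalladation may be reversible the selection is completed at CO insertion within the same pocket. The substrate helps, because ring A with its two ortho substituents (OH and Cl) is twisted out of the alkene plane while the guaiacyl ring stays conjugated, which makes the two aryl groups sterically very different, and because the ortho hydroxyl can hold the substrate near the metal. The step needs linear regiochemistry, facial selectivity and chemoselectivity: the alkene has no allylic hydrogen, so isomerisation is impossible, and the C–Cl bond with two ortho neighbours should not add to the small amount of arylphosphine-ligated zerovalent palladium at 60 °C. The benzyl ethers are inert to the acid co-catalyst in toluene.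

Step 8
Reactants: 13 2-methoxy-4-vinylphenol
Product: 14 1-(benzyloxy)-2-methoxy-4-vinylbenzene
Conditions: BnBr (1.1 eq), K2CO3 (1.5 eq), BHT (cat.), acetone, 40 °C
Reagents that add atoms: benzyl bromide, BrCc1ccccc1
Why: Williamson ether synthesis; the mild carbonate base and a radical inhibitor keep the styrene from polymerising.

Step 9
Reactants: 12 (R)-7-(benzyloxy)-4-[4-(benzyloxy)-3-methoxyphenyl]-5-chlorochroman-2-one; 14 1-(benzyloxy)-2-methoxy-4-vinylbenzene
Product: 15 (R)-7-(benzyloxy)-4-[4-(benzyloxy)-3-methoxyphenyl]-5-[(E)-4-(benzyloxy)-3-methoxystyryl]chroman-2-one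
Conditions: 14 (1.5 eq), Pd2(dba)3 (2.5 mol %), [HP(t-Bu)3]BF4 (10 mol %), Cy2NMe (1.5 eq), 1,4-dioxane, 100 °C, dark
Reagents that add atoms: none
Why: Mizoroki–Heck reaction of an aryl chloride; the monoligated zerovalent palladium–P(t-Bu)3 species inserts into the C5–Cl bond, the aryl group migrates to the unsubstituted alkene carbon of 14, and syn β-hydride elimination gives the E stilbene. The hindered tertiary amine takes up HCl without attacking the lactone, and C4 bears no acidic hydrogen, so its configuration should be kept.

Step 10
Reactants: 15 (R)-7-(benzyloxy)-4-[4-(benzyloxy)-3-methoxyphenyl]-5-[(E)-4-(benzyloxy)-3-methoxystyryl]chroman-2-one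
Product: 16 (R)-7-hydroxy-4-(4-hydroxy-3-methoxyphenyl)-5-[(E)-4-hydroxy-3-methoxystyryl]chroman-2-one
Conditions: BCl3 (1 M in CH2Cl2, 9 eq), C6HMe5 (12 eq), CH2Cl2, −78 °C; aq. NaHCO3 at −78 °C, dark
Reagents that add atoms: none
Why: Lewis-acid cleavage of aryl benzyl ethers with a cation scavenger; BCl3 coordinates the ether oxygens and pentamethylbenzene captures the benzyl cations by Friedel–Crafts alkylation before they can attack the electron-rich rings or the stilbene. At −78 °C the aryl methyl ethers, the lactone and the alkene should survive, and the quench with aqueous hydrogencarbonate instead of methanol avoids opening the lactone.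

**Compound list**

1 | 5-chlororesorcinol | Oc1cc(O)cc(Cl)c1 | starting material
2 | N-[(2-chloro-4,6-dihydroxyphenyl)methylidene]-N-methylmethanaminium chloride | C[N+](C)=Cc1c(O)cc(O)cc1Cl.[Cl-] | intermediate (not isolated)
3 | 2-chloro-4,6-dihydroxybenzaldehyde | O=Cc1c(O)cc(O)cc1Cl | intermediate
4 | 4-(benzyloxy)-2-chloro-6-hydroxybenzaldehyde | O=Cc1c(O)cc(OCc2ccccc2)cc1Cl | intermediate
5 | 4-bromo-2-methoxyphenol | COc1cc(Br)ccc1O | starting material
6 | 1-(benzyloxy)-4-bromo-2-methoxybenzene | COc1cc(Br)ccc1OCc1ccccc1 | intermediate
7 | [4-(benzyloxy)-3-methoxyphenyl]magnesium bromide | COc1cc([Mg]Br)ccc1OCc1ccccc1 | intermediate (not isolated)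
8 | [4-(benzyloxy)-2-chloro-6-hydroxyphenyl][4-(benzyloxy)-3-methoxyphenyl]methanol, racemic | COc1cc(C(O)c2c(O)cc(OCc3ccccc3)cc2Cl)ccc1OCc1ccccc1 | intermediate
9 | [4-(benzyloxy)-2-chloro-6-hydroxyphenyl][4-(benzyloxy)-3-methoxyphenyl]methanone | COc1cc(C(=O)c2c(O)cc(OCc3ccccc3)cc2Cl)ccc1OCc1ccccc1 | intermediate
10 | 5-(benzyloxy)-2-{1-[4-(benzyloxy)-3-methoxyphenyl]vinyl}-3-chlorophenol | C=C(c1ccc(OCc2ccccc2)c(OC)c1)c1c(O)cc(OCc2ccccc2)cc1Cl | intermediate
11 | carbon monoxide | [C-]#[O+] | starting material
12 | (R)-7-(benzyloxy)-4-[4-(benzyloxy)-3-methoxyphenyl]-5-chlorochroman-2-one | Clc1cc(OCc2ccccc2)cc2c1[C@@H](c1ccc(OCc3ccccc3)c(OC)c1)CC(=O)O2 | intermediate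
13 | 2-methoxy-4-vinylphenol | COc1cc(C=C)ccc1O | starting material
14 | 1-(benzyloxy)-2-methoxy-4-vinylbenzene | C=Cc1ccc(OCc2ccccc2)c(OC)c1 | intermediate
15 | (R)-7-(benzyloxy)-4-[4-(benzyloxy)-3-methoxyphenyl]-5-[(E)-4-(benzyloxy)-3-methoxystyryl]chroman-2-one | COc1cc(/C=C/c2cc(OCc3ccccc3)cc3c2[C@@H](c2ccc(OCc4ccccc4)c(OC)c2)CC(=O)O3)ccc1OCc1ccccc1 | intermediate
16 | (R)-7-hydroxy-4-(4-hydroxy-3-methoxyphenyl)-5-[(E)-4-hydroxy-3-methoxystyryl]chroman-2-one | COc1cc(/C=C/c2cc(O)cc3c2[C@@H](c2ccc(O)c(OC)c2)CC(=O)O3)ccc1O | target

**Step count and least certain steps**

Total step count: 10. Longest linear sequence: 8 steps (steps 1, 2, 4, 5, 6, 7, 9 and 10).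

Step 7 (key step).
- What may go wrong: hydropalladation may be slow because the alkene is attached to a ring with two ortho substituents. Facial discrimination may be insufficient. The acid co-catalyst may protonate the electron-rich alkene, leading to cationic dimerisation.
- Fallback: it sets out from salicylaldehyde 4 and Grignard reagent 7 and comes back to the route at 12. Aldehyde 4 is heated with ethyl (triphenylphosphoranylidene)acetate in N,N-diethylaniline (Wittig olefination followed by thermal lactonisation) to give 7-(benzyloxy)-5-chloro-2H-chromen-2-one F1. Reagent 7 is quenched with B(OMe)3 and then aqueous acid to give [4-(benzyloxy)-3-methoxyphenyl]boronic acid F2. Rhodium-catalysed asymmetric 1,4-addition of F2 to F1 ([Rh(acac)(C2H4)2], (R)-SEGPHOS or its antipode, dioxane/H2O, 60 °C) would then give 12. In this approach the C4–aryl bond, not the C4–H bond, is formed in the enantio-determining step, with the chiral aryl–rhodium species choosing the face of the coumarin.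

Step 6.
- What may go wrong: addition of the ylide may stall, because the carbonyl is deactivated by the phenoxide and shielded by the two ortho substituents of ring A.
- Fallback: it sets out from 9 and comes back at 10. MeMgBr (3.5 eq, THF, 0 to 40 °C) adds to the magnesium chelate of the hydroxy ketone and gives 5-(benzyloxy)-2-{1-[4-(benzyloxy)-3-methoxyphenyl]-1-hydroxyethyl}-3-chlorophenol F3. Catalytic TsOH in toluene at 40 °C then eliminates water through the stabilised diarylmethyl cation; only the methyl group can lose a proton, so 10 results. F3 could also be charged directly to the carbonylation, where the acid co-catalyst would dehydrate it in the flask.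

Step 9.
- What may go wrong: oxidative addition to the ortho-substituted chloride next to the C4 methine may be slow. The lactone may open at the temperature required. Alkene insertion may partly take the branched course.
- Fallback: it sets out from 12 and 14 and comes back at 15. Cross-metathesis of 14 with vinylboronic acid pinacol ester (second-generation Grubbs catalyst, CH2Cl2, 40 °C) gives (E)-2-[4-(benzyloxy)-3-methoxystyryl]-4,4,5,5-tetramethyl-1,3,2-dioxaborolane F4. Suzuki–Miyaura coupling of F4 with 12 (Pd(OAc)2, SPhos, anhydrous K3PO4, toluene, 80 °C) gives 15. Transmetalation replaces alkene insertion, so regiochemistry and alkene geometry are fixed by the boronate.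

Step 10.
- What may go wrong: the Lewis acid or the HCl formed may protonate the electron-rich stilbene and start oligomerisation. Benzyl cations may re-attach to the activated rings. A guaiacyl methyl ether may be lost. The lactone may open during the quench.
- Fallback: it sets out from 12 (and 13) and comes back at 16; the Lewis acid is used before the stilbene exists. BCl3 and pentamethylbenzene at −78 °C convert 12 into (R)-5-chloro-7-hydroxy-4-(4-hydroxy-3-methoxyphenyl)chroman-2-one F5. TBSCl and imidazole in DMF give (R)-7-(tert-butyldimethylsilyloxy)-4-[4-(tert-butyldimethylsilyloxy)-3-methoxyphenyl]-5-chlorochroman-2-one F6. Phenol 13 is silylated in the same way to tert-butyl(2-methoxy-4-vinylphenoxy)dimethylsilane F7. Heck coupling of F6 with F7 under the conditions of step 9 gives (R)-7-(tert-butyldimethylsilyloxy)-4-[4-(tert-butyldimethylsilyloxy)-3-methoxyphenyl]-5-[(E)-4-(tert-butyldimethylsilyloxy)-3-methoxystyryl]chroman-2-one F8. HF·pyridine in THF at 0 °C then gives 16 without any Lewis acid at the end.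

Step 4 (with step 5).
- What may go wrong: carbinol 8 may ionise to an ortho-quinone methide on work-up, since it has an ortho hydroxyl and two para-alkoxyaryl groups, and this would lead to oligomers. Addition to the magnesium phenoxide may also be slow.
- Fallback: it sets out from 4 and comes back at 9. Benzylation of 4 (BnBr, K2CO3, DMF) gives 2,4-bis(benzyloxy)-6-chlorobenzaldehyde F9. Addition of 7 gives [2,4-bis(benzyloxy)-6-chlorophenyl][4-(benzyloxy)-3-methoxyphenyl]methanol F10, which has no free phenol. MnO2 gives [2,4-bis(benzyloxy)-6-chlorophenyl][4-(benzyloxy)-3-methoxyphenyl]methanone F11. MgBr2·OEt2 in toluene/Et2O at 80 °C then cleaves only the benzyl ether ortho to the carbonyl, by chelation, to give 9.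

**Further compounds**

F1 | step 7 | 7-(benzyloxy)-5-chloro-2H-chromen-2-one | O=C1C=Cc2c(Cl)cc(OCc3ccccc3)cc2O1
F2 | step 7 | [4-(benzyloxy)-3-methoxyphenyl]boronic acid | COc1cc(B(O)O)ccc1OCc1ccccc1
F3 | step 6 | 5-(benzyloxy)-2-{1-[4-(benzyloxy)-3-methoxyphenyl]-1-hydroxyethyl}-3-chlorophenol, racemic | COc1cc(C(C)(O)c2c(O)cc(OCc3ccccc3)cc2Cl)ccc1OCc1ccccc1
F4 | step 9 | (E)-2-[4-(benzyloxy)-3-methoxystyryl]-4,4,5,5-tetramethyl-1,3,2-dioxaborolane | COc1cc(/C=C/B2OC(C)(C)C(C)(C)O2)ccc1OCc1ccccc1
F5 | step 10 | (R)-5-chloro-7-hydroxy-4-(4-hydroxy-3-methoxyphenyl)chroman-2-one | Clc1cc(O)cc2c1[C@@H](c1ccc(O)c(OC)c1)CC(=O)O2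
F6 | step 10 | (R)-7-(tert-butyldimethylsilyloxy)-4-[4-(tert-butyldimethylsilyloxy)-3-methoxyphenyl]-5-chlorochroman-2-one | Clc1cc(O[Si](C)(C)C(C)(C)C)cc2c1[C@@H](c1ccc(O[Si](C)(C)C(C)(C)C)c(OC)c1)CC(=O)O2
F7 | step 10 | tert-butyl(2-methoxy-4-vinylphenoxy)dimethylsilane | C=Cc1ccc(O[Si](C)(C)C(C)(C)C)c(OC)c1
F8 | step 10 | (R)-7-(tert-butyldimethylsilyloxy)-4-[4-(tert-butyldimethylsilyloxy)-3-methoxyphenyl]-5-[(E)-4-(tert-butyldimethylsilyloxy)-3-methoxystyryl]chroman-2-one | COc1cc(/C=C/c2cc(O[Si](C)(C)C(C)(C)C)cc3c2[C@@H](c2ccc(O[Si](C)(C)C(C)(C)C)c(OC)c2)CC(=O)O3)ccc1O[Si](C)(C)C(C)(C)C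
F9 | step 4 | 2,4-bis(benzyloxy)-6-chlorobenzaldehyde | O=Cc1c(OCc2ccccc2)cc(OCc2ccccc2)cc1Cl
F10 | step 4 | [2,4-bis(benzyloxy)-6-chlorophenyl][4-(benzyloxy)-3-methoxyphenyl]methanol, racemic | COc1cc(C(O)c2c(OCc3ccccc3)cc(OCc3ccccc3)cc2Cl)ccc1OCc1ccccc1
F11 | step 4 | [2,4-bis(benzyloxy)-6-chlorophenyl][4-(benzyloxy)-3-methoxyphenyl]methanone | COc1cc(C(=O)c2c(OCc3ccccc3)cc(OCc3ccccc3)cc2Cl)ccc1OCc1ccccc1
A1 | alternative 1 | tert-butyl (R)-3-{2,4-dihydroxy-6-[(E)-3-methoxy-4-(methoxymethoxy)styryl]phenyl}-3-[3-methoxy-4-(methoxymethoxy)phenyl]propanoate | COc1cc(/C=C/c2cc(O)cc(O)c2[C@@H](c2ccc(OCOC)c(OC)c2)CC(=O)OC(C)(C)C)ccc1OCOC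
A2 | alternative 1 | tert-butyl (R,E)-3,11-bis[3-methoxy-4-(methoxymethoxy)phenyl]-5,7,9-trioxoundec-10-enoate | COc1cc(/C=C/C(=O)CC(=O)CC(=O)C[C@@H](c2ccc(OCOC)c(OC)c2)CC(=O)OC(C)(C)C)ccc1OCOC
A3 | alternative 2 | (R)-4-[4-(tert-butyldimethylsilyloxy)-3-methoxyphenyl]-5-[(E)-4-(tert-butyldimethylsilyloxy)-3-methoxystyryl]-7-hydroxychroman-2-one | COc1cc(/C=C/c2cc(O)cc3c2[C@@H](c2ccc(O[Si](C)(C)C(C)(C)C)c(OC)c2)CC(=O)O3)ccc1O[Si](C)(C)C(C)(C)C
A4 | alternative 2 | (E)-3-[4-(tert-butyldimethylsilyloxy)-3-methoxyphenyl]acrylaldehyde | COc1cc(/C=C/C=O)ccc1O[Si](C)(C)C(C)(C)C
A5 | alternative 2 | (E)-5-[4-(tert-butyldimethylsilyloxy)-3-methoxystyryl]benzene-1,3-diol | COc1cc(/C=C/c2cc(O)cc(O)c2)ccc1O[Si](C)(C)C(C)(C)C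
A6 | alternative 3 | (R)-4-[3-methoxy-4-(triisopropylsilyloxy)phenyl]-2-oxo-7-(triisopropylsilyloxy)chroman-5-yl trifluoromethanesulfonate | FC(F)(F)S(=O)(=O)Oc1cc(O[Si](C(C)C)(C(C)C)C(C)C)cc2c1[C@@H](c1ccc(O[Si](C(C)C)(C(C)C)C(C)C)c(OC)c1)CC(=O)O2
A7 | alternative 3 | (R)-3-[3-methoxy-4-(triisopropylsilyloxy)phenyl]-1-oxo-6-(triisopropylsilyloxy)-2,3-dihydro-1H-inden-4-yl trifluoromethanesulfonate | O=C1C[C@H](c2ccc(O[Si](C(C)C)(C(C)C)C(C)C)c(OC)c2)c2c(OS(=O)(=O)C(F)(F)F)cc(O[Si](C(C)C)(C(C)C)C(C)C)cc12
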